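**Retrosynthetic overview**
- The target is an all-trans 2-aryl-3-(hydroxymethyl)-4-[aryl(hydroxy)methyl]oxolane. It comes from its primary O-silyl ether, and that from an acyclic triol by O(C7)→C9' ring closure on a primary tosylate (no stereocentre involved).
- The triol comes from LiBH4 opening of an all-trans α-[(S)-aryl(hydroxy)methyl]-β-(silyloxymethyl)-γ-aryl-γ-butyrolactone.
- The C7'–C8' bond comes from an aldol addition of the lactone potassium enolate to 3,4-dimethoxybenzaldehyde (sets C8' and C7').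
- The key C7–C8 bond comes from an Evans syn-aldol of an (R)-4-benzyloxazolidinone succinate imide with 3,4,5-trimethoxybenzaldehyde, lactonising to a trans paraconic acid derivative (COOH → CH2OSi).
- Ring order: γ-butyrolactone first (step 2), opened by reduction (step 7), oxolane closed last (step 8).

Assumption: lignan locants are used as labels (C7, C8, C9 on the trimethoxyphenyl half; C7', C8', C9' on the dimethoxyphenyl half); the target is (7R,8S,8'R,7'S), i.e. (S)-(3,4-dimethoxyphenyl)[(3R,4S,5R)-4-(hydroxymethyl)-5-(3,4,5-trimethoxyphenyl)oxolan-3-yl]methanol.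

**Route**

Step 1
Reactants: 1 (R)-4-benzyl-1,3-oxazolidin-2-one; 2 methyl 4-chloro-4-oxobutanoate
Product: 3 methyl 4-[(4R)-4-benzyl-2-oxo-1,3-oxazolidin-3-yl]-4-oxobutanoate
Conditions: n-BuLi, THF, −78 °C; then 2, −78 → 0 °C
Reagents that add atoms: none
Why: N-acylation of the lithiated oxazolidinone (nucleophilic acyl substitution) is far faster at the acid chloride than at the methyl ester at −78 °C, so the mono-imide forms cleanly and no stereocentre is created.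

Step 2
Reactants: 3 methyl 4-[(4R)-4-benzyl-2-oxo-1,3-oxazolidin-3-yl]-4-oxobutanoate; 4 3,4,5-trimethoxybenzaldehyde
Product: 6 (4R)-4-benzyl-3-{[(2R,3R)-5-oxo-2-(3,4,5-trimethoxyphenyl)oxolan-3-yl]carbonyl}-1,3-oxazolidin-2-one, via syn-aldol adduct 5 (not isolated)
Conditions: Bu2BOTf, i-Pr2NEt, CH2Cl2, 0 °C; 4, −78 → 0 °C; pH 7 KH2PO4/Na2HPO4 buffer, MeOH, 30% H2O2, 0 °C; then pyridinium p-toluenesulfonate (cat.), CH2Cl2, rt
Reagents that add atoms: none
Why: Evans syn-aldol reaction in which Bu2BOTf/i-Pr2NEt enolises only the imide to the Z-boron enolate, the Zimmerman–Traxler chair with opposed imide dipoles lets the aldehyde add to the enolate face opposite the benzyl group (setting C8 and C7, both R in 5, syn), and the benzylic hydroxyl then lactonises onto the methyl ester to give the trans γ-lactone.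

Step 3
Reactants: 6 (4R)-4-benzyl-3-{[(2R,3R)-5-oxo-2-(3,4,5-trimethoxyphenyl)oxolan-3-yl]carbonyl}-1,3-oxazolidin-2-one
Product: 8 (2R,3R)-5-oxo-2-(3,4,5-trimethoxyphenyl)oxolane-3-carboxylic acid, via peroxy acid 7 (not isolated)
Conditions: LiOH·H2O, 30% H2O2, THF/H2O 3:1, 0 °C; aq. Na2SO3; 1 M HCl to pH 2
Reagents that add atoms: hydrogen peroxide (OO)
Why: Lithium hydroperoxide cleavage of the N-acyl oxazolidinone, in which the hydroperoxide anion attacks the exocyclic imide carbonyl, the peroxy acid is reduced by sulfite, acidification re-closes any opened lactone, and neither stereocentre is touched at 0 °C.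

Step 4
Reactants: 8 (2R,3R)-5-oxo-2-(3,4,5-trimethoxyphenyl)oxolane-3-carboxylic acid
Product: 9 (4S,5R)-4-(hydroxymethyl)-5-(3,4,5-trimethoxyphenyl)oxolan-2-one
Conditions: BH3·SMe2, THF, 0 °C → rt; MeOH quench
Reagents that add atoms: none
Why: Chemoselective borane reduction of the carboxylic acid (via its acyloxyborane) is much faster than reduction of the γ-lactone, so only COOH becomes CH2OH and both stereocentres are kept.

Step 5
Reactants: 9 (4S,5R)-4-(hydroxymethyl)-5-(3,4,5-trimethoxyphenyl)oxolan-2-one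
Product: 10 (4S,5R)-4-{[tert-butyl(diphenyl)silyl]oxymethyl}-5-(3,4,5-trimethoxyphenyl)oxolan-2-one
Conditions: t-BuPh2SiCl, imidazole, DMF, 0 °C → rt
Reagents that add atoms: tert-butyl(chloro)diphenylsilane, CC(C)(C)[Si](Cl)(c1ccccc1)c1ccccc1
Why: Silylation of the primary alcohol gives a base- and hydride-stable ether that blocks translactonisation and keeps C9–OH distinct from the C9' hydroxyl unveiled later.

Step 6
Reactants: 10 (4S,5R)-4-{[tert-butyl(diphenyl)silyl]oxymethyl}-5-(3,4,5-trimethoxyphenyl)oxolan-2-one; 11 3,4-dimethoxybenzaldehyde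
Product: 12 (3S,4S,5R)-4-{[tert-butyl(diphenyl)silyl]oxymethyl}-3-[(S)-(3,4-dimethoxyphenyl)(hydroxy)methyl]-5-(3,4,5-trimethoxyphenyl)oxolan-2-one
Conditions: KN(SiMe3)2, THF, −78 °C; 11, −78 °C; AcOH quench at −78 °C; chromatography
Reagents that add atoms: none
Why: Intermolecular aldol addition of the lactone potassium enolate, in which the aldehyde adds to the face anti to the adjacent C4 silyloxymethyl group (3,4-trans, sets C8') and the potassium enolate is expected to react through an open transition state with erythro (syn) preference to give the (S)-carbinol at C7', the minor C7' epimer being removed by chromatography.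

Step 7
Reactants: 12 (3S,4S,5R)-4-{[tert-butyl(diphenyl)silyl]oxymethyl}-3-[(S)-(3,4-dimethoxyphenyl)(hydroxy)methyl]-5-(3,4,5-trimethoxyphenyl)oxolan-2-one
Product: 13 (1S,2R,3S,4R)-3-{[tert-butyl(diphenyl)silyl]oxymethyl}-1-(3,4-dimethoxyphenyl)-2-(hydroxymethyl)-4-(3,4,5-trimethoxyphenyl)butane-1,4-diol
Conditions: LiBH4, THF, 0 °C → rt; H2O quench
Reagents that add atoms: none
Why: Hydride reduction of the lactone to the 1,4-diol with LiBH4 breaks only the acyl C–O bond, so the silyl ether and all four stereocentres are unchanged.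

Step 8
Reactants: 13 (1S,2R,3S,4R)-3-{[tert-butyl(diphenyl)silyl]oxymethyl}-1-(3,4-dimethoxyphenyl)-2-(hydroxymethyl)-4-(3,4,5-trimethoxyphenyl)butane-1,4-diol
Product: 15 (S)-[(3R,4S,5R)-4-{[tert-butyl(diphenyl)silyl]oxymethyl}-5-(3,4,5-trimethoxyphenyl)oxolan-3-yl](3,4-dimethoxyphenyl)methanol, via primary tosylate 14 (not isolated)
Conditions: TsCl (1.2 equiv), pyridine, 4-(dimethylamino)pyridine (cat.), 0 °C → rt, then 45 °C
Reagents that add atoms: none
Why: Selective sulfonylation of the only primary hydroxyl followed by intramolecular Williamson etherification (5-exo-tet SN2 at C9' by the C7 hydroxyl) closes the oxolane without touching a stereocentre, whereas closure by the C7' hydroxyl would give a strained oxetane.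

Step 9
Reactants: 15 (S)-[(3R,4S,5R)-4-{[tert-butyl(diphenyl)silyl]oxymethyl}-5-(3,4,5-trimethoxyphenyl)oxolan-3-yl](3,4-dimethoxyphenyl)methanol
Product: 16 (S)-(3,4-dimethoxyphenyl)[(3R,4S,5R)-4-(hydroxymethyl)-5-(3,4,5-trimethoxyphenyl)oxolan-3-yl]methanol
Conditions: Bu4NF, THF, 0 °C → rt
Reagents that add atoms: none
Why: Fluoride-mediated desilylation frees the primary alcohol under conditions that leave the benzylic alcohol, the aryl ethers and the oxolane untouched, giving the target.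

**Compound list**
1 | (R)-4-benzyl-1,3-oxazolidin-2-one | O=C1N[C@H](Cc2ccccc2)CO1 | starting material
2 | methyl 4-chloro-4-oxobutanoate | COC(=O)CCC(Cl)=O | starting material
3 | methyl 4-[(4R)-4-benzyl-2-oxo-1,3-oxazolidin-3-yl]-4-oxobutanoate | COC(=O)CCC(=O)N1[C@H](Cc2ccccc2)COC1=O | intermediate
4 | 3,4,5-trimethoxybenzaldehyde | COc1cc(C=O)cc(OC)c1OC | starting material
5 | methyl (3R,4R)-3-{[(4R)-4-benzyl-2-oxo-1,3-oxazolidin-3-yl]carbonyl}-4-hydroxy-4-(3,4,5-trimethoxyphenyl)butanoate (syn-aldol adduct) | COC(=O)C[C@@H](C(=O)N1[C@H](Cc2ccccc2)COC1=O)[C@@H](O)c1cc(OC)c(OC)c(OC)c1 | intermediate (not isolated)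
6 | (4R)-4-benzyl-3-{[(2R,3R)-5-oxo-2-(3,4,5-trimethoxyphenyl)oxolan-3-yl]carbonyl}-1,3-oxazolidin-2-one | O=C1C[C@@H](C(=O)N2[C@H](Cc3ccccc3)COC2=O)[C@H](c2cc(OC)c(OC)c(OC)c2)O1 | intermediate
7 | (2R,3R)-5-oxo-2-(3,4,5-trimethoxyphenyl)oxolane-3-carboperoxoic acid (peroxy acid) | O=C1C[C@@H](C(=O)OO)[C@H](c2cc(OC)c(OC)c(OC)c2)O1 | intermediate (not isolated)
8 | (2R,3R)-5-oxo-2-(3,4,5-trimethoxyphenyl)oxolane-3-carboxylic acid | O=C1C[C@@H](C(=O)O)[C@H](c2cc(OC)c(OC)c(OC)c2)O1 | intermediate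
9 | (4S,5R)-4-(hydroxymethyl)-5-(3,4,5-trimethoxyphenyl)oxolan-2-one | O=C1C[C@@H](CO)[C@H](c2cc(OC)c(OC)c(OC)c2)O1 | intermediate
10 | (4S,5R)-4-{[tert-butyl(diphenyl)silyl]oxymethyl}-5-(3,4,5-trimethoxyphenyl)oxolan-2-one | O=C1C[C@@H](CO[Si](c2ccccc2)(c2ccccc2)C(C)(C)C)[C@H](c2cc(OC)c(OC)c(OC)c2)O1 | intermediate
11 | 3,4-dimethoxybenzaldehyde | COc1ccc(C=O)cc1OC | starting material
12 | (3S,4S,5R)-4-{[tert-butyl(diphenyl)silyl]oxymethyl}-3-[(S)-(3,4-dimethoxyphenyl)(hydroxy)methyl]-5-(3,4,5-trimethoxyphenyl)oxolan-2-one | O=C1[C@H]([C@H](O)c2ccc(OC)c(OC)c2)[C@@H](CO[Si](c2ccccc2)(c2ccccc2)C(C)(C)C)[C@H](c2cc(OC)c(OC)c(OC)c2)O1 | intermediate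
13 | (1S,2R,3S,4R)-3-{[tert-butyl(diphenyl)silyl]oxymethyl}-1-(3,4-dimethoxyphenyl)-2-(hydroxymethyl)-4-(3,4,5-trimethoxyphenyl)butane-1,4-diol | OC[C@H]([C@H](O)c1ccc(OC)c(OC)c1)[C@@H](CO[Si](c1ccccc1)(c1ccccc1)C(C)(C)C)[C@@H](O)c1cc(OC)c(OC)c(OC)c1 | intermediate
14 | (2R,3S,4R)-3-{[tert-butyl(diphenyl)silyl]oxymethyl}-2-[(S)-(3,4-dimethoxyphenyl)(hydroxy)methyl]-4-hydroxy-4-(3,4,5-trimethoxyphenyl)butyl 4-methylbenzenesulfonate (primary tosylate) | Cc1ccc(S(=O)(=O)OC[C@H]([C@H](O)c2ccc(OC)c(OC)c2)[C@@H](CO[Si](c2ccccc2)(c2ccccc2)C(C)(C)C)[C@@H](O)c2cc(OC)c(OC)c(OC)c2)cc1 | intermediate (not isolated)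
15 | (S)-[(3R,4S,5R)-4-{[tert-butyl(diphenyl)silyl]oxymethyl}-5-(3,4,5-trimethoxyphenyl)oxolan-3-yl](3,4-dimethoxyphenyl)methanol | COc1ccc([C@@H](O)[C@H]2CO[C@@H](c3cc(OC)c(OC)c(OC)c3)[C@@H]2CO[Si](c2ccccc2)(c2ccccc2)C(C)(C)C)cc1OC | intermediate
16 | (S)-(3,4-dimethoxyphenyl)[(3R,4S,5R)-4-(hydroxymethyl)-5-(3,4,5-trimethoxyphenyl)oxolan-3-yl]methanol | COc1ccc([C@@H](O)[C@H]2CO[C@@H](c3cc(OC)c(OC)c(OC)c3)[C@@H]2CO)cc1OC | target

**Totals**
Total step count: 9. Longest linear sequence: 9 steps (1 → 16).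

**Three steps most likely to fail**

Step 6 (C7' selectivity of the lactone aldol; the erythro preference of the potassium enolate is the least certain stereochemical call in the route). The fallback sets out from 10 and comes back at 12. The lithium enolate of 10 (LiN(SiMe3)2, 2.1 equiv, THF, −78 °C) is C-acylated with 3,4-dimethoxybenzoyl chloride in a crossed Claisen condensation to the trans β-keto lactone (3S,4S,5R)-4-{[tert-butyl(diphenyl)silyl]oxymethyl}-3-(3,4-dimethoxybenzoyl)-5-(3,4,5-trimethoxyphenyl)oxolan-2-one F4. The ketone of F4 is then reduced with Zn(BH4)2 (Et2O, −20 °C) under chelation control, zinc bridging the ketone and lactone carbonyls so that hydride arrives from the face opposite C4, which should give the syn alcohol 12.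

Step 2 (the ester-bearing imide may enolise or lactonise less cleanly than a simple acyl imide). The fallback sets out from 1 and 4 and comes back at 6. Compound 1 is acylated (n-BuLi, pent-4-enoyl chloride) to (4R)-4-benzyl-3-(pent-4-enoyl)-1,3-oxazolidin-2-one F1. The same Bu2BOTf/i-Pr2NEt aldol with 4 gives (4R)-4-benzyl-3-{(2R)-2-[(R)-hydroxy(3,4,5-trimethoxyphenyl)methyl]pent-4-enoyl}-1,3-oxazolidin-2-one F2. Cleavage of the terminal alkene (OsO4 cat., NaIO4, 2,6-lutidine, dioxane/H2O) gives a hydroxy aldehyde that closes to the lactol (4R)-4-benzyl-3-{[(2R,3R)-5-hydroxy-2-(3,4,5-trimethoxyphenyl)oxolan-3-yl]carbonyl}-1,3-oxazolidin-2-one F3 (anomer mixture). Oxidation of F3 with 2,2,6,6-tetramethylpiperidin-1-oxyl (cat.) and PhI(OAc)2 gives lactone 6.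

Step 8 (mono-tosylation and closure with two free benzylic hydroxyls present; over-sulfonylation or fragmentation of the 1,3-hydroxy tosylate could intrude). The fallback sets out from 12 and comes back at 16. The C7' hydroxyl is silylated (t-BuMe2SiOTf, 2,6-lutidine, CH2Cl2, −78 °C) to (3S,4S,5R)-3-[(S)-{[tert-butyl(dimethyl)silyl]oxy}(3,4-dimethoxyphenyl)methyl]-4-{[tert-butyl(diphenyl)silyl]oxymethyl}-5-(3,4,5-trimethoxyphenyl)oxolan-2-one F5. LiBH4 in THF gives (1R,2S,3R)-2-{[tert-butyl(diphenyl)silyl]oxymethyl}-3-[(S)-{[tert-butyl(dimethyl)silyl]oxy}(3,4-dimethoxyphenyl)methyl]-1-(3,4,5-trimethoxyphenyl)butane-1,4-diol F6. TsCl/pyridine gives the primary tosylate (2R,3S,4R)-3-{[tert-butyl(diphenyl)silyl]oxymethyl}-2-[(S)-{[tert-butyl(dimethyl)silyl]oxy}(3,4-dimethoxyphenyl)methyl]-4-hydroxy-4-(3,4,5-trimethoxyphenyl)butyl 4-methylbenzenesulfonate F7. NaH in THF at 0 °C then closes the ring to the bis-silyl ether tert-butyl{(S)-[(3R,4S,5R)-4-{[tert-butyl(diphenyl)silyl]oxymethyl}-5-(3,4,5-trimethoxyphenyl)oxolan-3-yl](3,4-dimethoxyphenyl)methoxy}dimethylsilane F8, and Bu4NF in THF removes both silyl groups to give 16.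

Further compounds
F1 | step 2 | (4R)-4-benzyl-3-(pent-4-enoyl)-1,3-oxazolidin-2-one | C=CCCC(=O)N1[C@H](Cc2ccccc2)COC1=O
F2 | step 2 | (4R)-4-benzyl-3-{(2R)-2-[(R)-hydroxy(3,4,5-trimethoxyphenyl)methyl]pent-4-enoyl}-1,3-oxazolidin-2-one | C=CC[C@@H](C(=O)N1[C@H](Cc2ccccc2)COC1=O)[C@@H](O)c1cc(OC)c(OC)c(OC)c1
F3 | step 2 | (4R)-4-benzyl-3-{[(2R,3R)-5-hydroxy-2-(3,4,5-trimethoxyphenyl)oxolan-3-yl]carbonyl}-1,3-oxazolidin-2-one (anomer mixture) | OC1C[C@@H](C(=O)N2[C@H](Cc3ccccc3)COC2=O)[C@H](c2cc(OC)c(OC)c(OC)c2)O1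
F4 | step 6 | (3S,4S,5R)-4-{[tert-butyl(diphenyl)silyl]oxymethyl}-3-(3,4-dimethoxybenzoyl)-5-(3,4,5-trimethoxyphenyl)oxolan-2-one | O=C1[C@H](C(=O)c2ccc(OC)c(OC)c2)[C@@H](CO[Si](c2ccccc2)(c2ccccc2)C(C)(C)C)[C@H](c2cc(OC)c(OC)c(OC)c2)O1
F5 | step 8 | (3S,4S,5R)-3-[(S)-{[tert-butyl(dimethyl)silyl]oxy}(3,4-dimethoxyphenyl)methyl]-4-{[tert-butyl(diphenyl)silyl]oxymethyl}-5-(3,4,5-trimethoxyphenyl)oxolan-2-one | O=C1[C@H]([C@H](O[Si](C)(C)C(C)(C)C)c2ccc(OC)c(OC)c2)[C@@H](CO[Si](c2ccccc2)(c2ccccc2)C(C)(C)C)[C@H](c2cc(OC)c(OC)c(OC)c2)O1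
F6 | step 8 | (1R,2S,3R)-2-{[tert-butyl(diphenyl)silyl]oxymethyl}-3-[(S)-{[tert-butyl(dimethyl)silyl]oxy}(3,4-dimethoxyphenyl)methyl]-1-(3,4,5-trimethoxyphenyl)butane-1,4-diol | OC[C@H]([C@H](O[Si](C)(C)C(C)(C)C)c1ccc(OC)c(OC)c1)[C@@H](CO[Si](c1ccccc1)(c1ccccc1)C(C)(C)C)[C@@H](O)c1cc(OC)c(OC)c(OC)c1
F7 | step 8 | (2R,3S,4R)-3-{[tert-butyl(diphenyl)silyl]oxymethyl}-2-[(S)-{[tert-butyl(dimethyl)silyl]oxy}(3,4-dimethoxyphenyl)methyl]-4-hydroxy-4-(3,4,5-trimethoxyphenyl)butyl 4-methylbenzenesulfonate | Cc1ccc(S(=O)(=O)OC[C@H]([C@H](O[Si](C)(C)C(C)(C)C)c2ccc(OC)c(OC)c2)[C@@H](CO[Si](c2ccccc2)(c2ccccc2)C(C)(C)C)[C@@H](O)c2cc(OC)c(OC)c(OC)c2)cc1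
F8 | step 8 | tert-butyl{(S)-[(3R,4S,5R)-4-{[tert-butyl(diphenyl)silyl]oxymethyl}-5-(3,4,5-trimethoxyphenyl)oxolan-3-yl](3,4-dimethoxyphenyl)methoxy}dimethylsilane | COc1ccc([C@@H](O[Si](C)(C)C(C)(C)C)[C@H]2CO[C@@H](c3cc(OC)c(OC)c(OC)c3)[C@@H]2CO[Si](c2ccccc2)(c2ccccc2)C(C)(C)C)cc1OC
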